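in all of them: solid substrate 0.020 M
- larch: enzyme 1 µM; run made earlier
- elm: enzyme 1.5 µM; run made earlier
- flask: enzyme 2.0 µM

| run | time / d | product / % | solid substrate / % |
|---|---|---|---|
| larch | 0.333 | 17.3 | 82.8 |
| larch | 1.04 | 53.7 | 46.0 |
| larch | 1.67 | 85.5 | 13.6 |
| larch | 3.00 | 99.9 | 0.1 |
| larch | 4.00 | 99.8 | 0.2 |
| larch | 5.00 | 100.0 | 0 |
| larch | 6.00 | 100.2 | 0.2 |
| elm | 0.500 | 25.8 | 73.9 |
| elm | 0.833 | 42.7 | 56.7 |
| elm | 1.25 | 64.8 | 35.2 |
| elm | 1.67 | 86.1 | 13.3 |
| elm | 3.00 | 99.9 | 0.1 |
| elm | 4.00 | 99.7 | 0 |
| elm | 6.00 | 100.0 | 0 |

(readings scatter by 0.3 percentage points)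

* factor on the rate of making product when 50% of the solid substrate are converted (what has only dissolved counts as not reacted) if enzyme is charged twice over
* factor on the rate when 50% of the solid substrate are converted (what has only dissolved counts as not reacted) if enzyme is charged at 20 µM instead

Take the larch run and watch the solid substrate left, not the product made. Between 0.333 d and 1.67 d it falls from 82.8% to 13.6%, which gives a fall rate of 0.518 /d: the fraction of the charge that leaves the solid per day.

Reckon the same way on the elm run, between 0.500 d and 1.67 d, and get 0.518 /d. So 1.50 times the enzyme changes the rate by a factor of 1.00, read from readings that scatter by 0.3 percentage points. Over these two spans the fraction left drops by about equal amounts per day, not by equal shares. Because the elm fall rate matches the larch one, treat the supply from the solid as the rate-limiting step.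

Decide, then, to leave the enzyme at 2.0 µM and not to pay for 20 µM. My own reckoning gives a factor of 1.00 for doubling and for 20 µM, though both amounts lie beyond the 1.5 µM of the elm run, the second far beyond. The fall rate, a reading from the two earlier runs, puts 50% conversion in the flask at 0.966 d.

The forecast gives 1 for doubling (range 0.97 to 1.05) and 1 at 20 µM (range 0.93 to 1.2), in its words: “Rate is therefore not set by enzyme.”

The flask gives 1.01 for doubling and 1.01 at 20 µM, and it reaches 50% conversion at 0.964 d.

    starting material + enzyme → product + enzyme, rate k1*[starting material]*[enzyme]/(1 + ([starting material]/Km1)) (9.40 mM, k = 1600 /M/s)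
    solid substrate ⇌ starting material, rate k2*(cs2 - [starting material]) while solid is left; crystals form when [starting material] > cs2 (solubility = 8.10 mM, k = 1.50 × 10⁻⁵ /s)
    enzyme → spent catalyst (k = 5.80 × 10⁻⁶ /s)

At 0.964 d the flask makes starting material 1.00 times as fast as it uses it up, each step taken net, and half of each step's turnover up to 8.00 d is done at matching times, 0.958 d for the dissolving against 0.964 d for the step to product. Carry the reckoned 0.966 d to the flask at 20 µM: with a rate constant of 0.50 /d for enzyme turning into spent catalyst it gives a spent share of 38.3% of the catalyst, and in that flask 38.0% of the catalyst is spent catalyst at 50% conversion.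

The readings are simulated with made-up constants, and the scatter is random.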